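The 1,2-dioxane is disconnected at its O–O bond and at C3–C4/C5–C6. The two peroxide-bearing ring carbons C3 and C6, joined by the C4–C5 bridge, are treated as the olefinic carbons of a cyclobutene that ozone re-links through O1–O2. The key step is a cobalt-catalysed enantioselective [2+2] union of but-1-yne and but-1-ene. In one operation it delivers all four ring carbons, both ring ethyl groups and the C4 stereocentre as (S)-1,3-diethylcyclobutene; its precursors are simply the two C4 gases, neither carrying a directing group. Ozonolysis in methanol, two peroxycarbenium substitutions (allyl at C6, acetate at C3) and a metathesis/diimide/Julia–Kocienski chain extension complete the target.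

Key step: step 1

Assumption: the acetal carbons C3 and C6 of 4, 5 and 7 are carried as epimer mixtures because each is ionised later, and in steps 1 and 5 the catalyst antipode is the one that gives the configuration drawn ((S)-3 maps onto 4S because the CIP ranking at that carbon does not change on ring cleavage).

Step 1
Reactants: 1 but-1-yne; 2 but-1-ene
Product: 3 (S)-1,3-diethylcyclobut-1-ene
Conditions: [(L*)CoBr2] (10 mol%; L* = chiral 1,3-bisphosphine such as BDPP or a phosphino-oxazoline, chosen by screening), Zn, NaBArF4, CH2Cl2, sealed tube, rt; 2 (4 equiv), 1 added slowly; product distilled or used as a filtered solution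
Reagents that add atoms: none
Why: Proposed new method: a cationic cobalt(I) centre bearing a chiral P,P or P,N ligand should bind both π-partners, couple them oxidatively to a cobaltacyclopentene and release the product by C(sp2)–C(sp3) reductive elimination; the closest known reaction type is the cobalt(I)-catalysed enantioselective [2+2] cycloaddition of internal alkynes with alkenes, which has not been shown for a terminal alkyne paired with an unactivated 1-alkene. The cyclobutene ring is closed by that reductive elimination, a contraction of the five-membered metallacycle that completes a formal intermolecular [2+2] and forms the two bonds that become C3–C4 and C5–C6 of the dioxane. The one new stereocentre, the CH(Et) carbon that becomes C4, is controlled by the ligand alone, which must choose the enantiotopic face of but-1-ene in the C–C bond-forming oxidative coupling. The step needs chemoselectivity for cross-coupling over alkyne oligomerisation, head-to-tail regioselectivity and face selectivity. Only the regiochemistry has substrate support: the 1,3-diethyl isomer is the one pathway in which neither the oxidative coupling nor the reductive elimination has to join two ethyl-bearing carbons, whereas the 1,4-isomer requires one such congested bond. Excess alkene and slow alkyne addition are meant to secure the chemoselectivity.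

Step 2
Reactants: 3 (S)-1,3-diethylcyclobut-1-ene
Product: 5 (4S)-4,6-diethyl-3,6-dimethoxy-1,2-dioxane (epimers at C3 and C6), via 6-methoxy-1,2-dioxan-3-ol 4 (not isolated)
Conditions: O3, MeOH/CH2Cl2 (3:1), −78 °C; N2 purge, no reductant; then TsOH·H2O (cat.), MeOH, 0 °C → rt; NaHCO3
Reagents that add atoms: ozone, [O-][O+]=O; methanol, CO
Why: Criegee ozonolysis with methanol capture: the carbonyl oxide is trapped as an α-methoxy hydroperoxide whose OOH adds to the 1,4-related carbonyl to close the six-membered hemiperacetal 4, and acid-catalysed acetal exchange caps C3 as OMe, while C4 is not involved and keeps its configuration.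

Step 3
Reactants: 5 (4S)-4,6-diethyl-3,6-dimethoxy-1,2-dioxane; 6 allyltrimethylsilane
Product: 7 (4S,6S)-4,6-diethyl-3-methoxy-6-(prop-2-en-1-yl)-1,2-dioxane (C3 epimers)
Conditions: TiCl4 (1.0 equiv), 6 (2 equiv), CH2Cl2, −78 °C
Reagents that add atoms: none
Why: Hosomi–Sakurai allylation of a peroxycarbenium ion: TiCl4 should ionise the more substituted C6 ketal methoxy group before the C3 acetal one, and the allylsilane adds along the axial trajectory of the half-chair that keeps the C4 ethyl pseudo-equatorial, so allyl enters trans to C4–Et and C6 becomes S (1,3-induction from C4).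

Step 4
Reactants: 7 (4S,6S)-4,6-diethyl-3-methoxy-6-(prop-2-en-1-yl)-1,2-dioxane; 8 tert-butyl[(1-methoxyethenyl)oxy]dimethylsilane
Product: 9 methyl 2-[(3S,4S,6S)-4,6-diethyl-6-(prop-2-en-1-yl)-1,2-dioxan-3-yl]acetate
Conditions: TiCl4 (1.1 equiv), 8 (2 equiv), CH2Cl2, −78 → −40 °C
Reagents that add atoms: none
Why: Mukaiyama-type addition of a silyl ketene acetal to the C3 peroxycarbenium ion: the ring is locked with C4–Et and C6–Et pseudo-equatorial (the flipped form would set them 1,3-diaxial), so axial attack should place CH2CO2Me cis to C4–Et and trans to the C6 allyl group (3S), and the ketene acetal is far more nucleophilic than the pendant terminal alkene.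

Step 5
Reactants: 10 2,5-dihydrofuran; 11 ethylmagnesium chloride
Product: 12 (2R)-2-ethylbut-3-en-1-ol
Conditions: ethylenebis(tetrahydroindenyl)zirconium binolate or dichloride (10 mol%, resolved), 11 (5 equiv), THF, rt; aq NH4Cl
Reagents that add atoms: none
Why: Zirconocene-catalysed asymmetric carbomagnesation (ethylmagnesation) of a cyclic allylic ether: the zirconocene–ethene complex inserts the ring alkene, Zr–Mg exchange and β-alkoxide elimination open the ring, and the C2-symmetric ansa-ligand selects the alkene face that is carbometallated, which sets C2 as R.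

Step 6
Reactants: 9 methyl 2-[(3S,4S,6S)-4,6-diethyl-6-(prop-2-en-1-yl)-1,2-dioxan-3-yl]acetate; 12 (2R)-2-ethylbut-3-en-1-ol
Product: 13 methyl 2-[(3S,4S,6S)-4,6-diethyl-6-[(2E,4R)-4-ethyl-5-hydroxypent-2-en-1-yl]-1,2-dioxan-3-yl]acetate (mainly E; geometry immaterial)
Conditions: Hoveyda–Grubbs II (5 mol%), 12 (3 equiv), CH2Cl2, 40 °C
Reagents that add atoms: none
Why: Olefin cross-metathesis of the unhindered terminal alkene of 9 with an excess of the allylically branched partner 12, which homodimerises slowly; ruthenium carbenes leave dialkyl peroxides, esters and free alcohols intact, and no stereocentre is touched.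

Step 7
Reactants: 13 methyl 2-[(3S,4S,6S)-4,6-diethyl-6-[(2E,4R)-4-ethyl-5-hydroxypent-2-en-1-yl]-1,2-dioxan-3-yl]acetate
Product: 14 methyl 2-[(3S,4S,6S)-4,6-diethyl-6-[(4R)-4-ethyl-5-hydroxypentyl]-1,2-dioxan-3-yl]acetate
Conditions: KO2CN=NCO2K (excess, in portions), AcOH, MeOH/CH2Cl2, 0 °C → rt
Reagents that add atoms: none
Why: Diimide reduction: concerted syn transfer of H2 from HN=NH saturates the non-polar C=C, while the O–O bond, which would not survive catalytic hydrogenation, and the ester are left alone.

Step 8
Reactants: 14 methyl 2-[(3S,4S,6S)-4,6-diethyl-6-[(4R)-4-ethyl-5-hydroxypentyl]-1,2-dioxan-3-yl]acetate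
Product: 15 methyl 2-[(3S,4S,6S)-4,6-diethyl-6-[(4R)-4-ethyl-5-oxopentyl]-1,2-dioxan-3-yl]acetate
Conditions: Dess–Martin periodinane, NaHCO3, CH2Cl2, 0 °C → rt; used at once
Reagents that add atoms: none
Why: Dess–Martin oxidation of the primary alcohol is non-basic and peroxide-compatible, so the α-stereocentre of the new aldehyde should keep its configuration.

Step 9
Reactants: 16 1-phenyl-1H-tetrazole-5-thiol; 17 1-bromopropane
Product: 18 1-phenyl-5-(propylsulfanyl)-1H-tetrazole
Conditions: K2CO3, acetone, rt
Reagents that add atoms: none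
Why: SN2 S-alkylation of the thiolate by a primary bromide.

Step 10
Reactants: 18 1-phenyl-5-(propylsulfanyl)-1H-tetrazole
Product: 19 1-phenyl-5-(propane-1-sulfonyl)-1H-tetrazole
Conditions: (NH4)6Mo7O24·4H2O (cat.), 30% H2O2, EtOH, 0 °C → rt
Reagents that add atoms: hydrogen peroxide, OO
Why: Molybdate-catalysed peroxide oxidation of the sulfide to the sulfone, the standard access to Julia–Kocienski reagents.

Step 11
Reactants: 15 methyl 2-[(3S,4S,6S)-4,6-diethyl-6-[(4R)-4-ethyl-5-oxopentyl]-1,2-dioxan-3-yl]acetate; 19 1-phenyl-5-(propane-1-sulfonyl)-1H-tetrazole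
Product: 20 methyl 2-[(3S,4S,6S)-4,6-diethyl-6-[(4R,5E)-4-ethyloct-5-en-1-yl]-1,2-dioxan-3-yl]acetate (CNP0124952.2)
Conditions: 19 (1.2 equiv), KHMDS (1.1 equiv), DME, −60 °C; then 15, −60 °C → rt
Reagents that add atoms: none
Why: Julia–Kocienski olefination: the premetallated phenyltetrazolyl sulfone adds to the aldehyde and Smiles rearrangement with loss of SO2 and the tetrazolone gives the alkene, E geometry being favoured by potassium in DME and by the α-branched aldehyde, while the weakly basic sulfonyl carbanion, used near-stoichiometrically at low temperature, should spare the β-peroxy ester and the α-stereocentre.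

Compound list
1 | but-1-yne | CCC#C | starting material
2 | but-1-ene | CCC=C | starting material
3 | (S)-1,3-diethylcyclobut-1-ene | CCC1=C[C@@H](CC)C1 | intermediate
4 | (4S)-4,6-diethyl-6-methoxy-1,2-dioxan-3-ol (epimers at C3 and C6) | COC1(CC)C[C@H](CC)C(O)OO1 | intermediate
5 | (4S)-4,6-diethyl-3,6-dimethoxy-1,2-dioxane (epimers at C3 and C6) | COC1(CC)C[C@H](CC)C(OC)OO1 | intermediate
6 | allyltrimethylsilane | C=CC[Si](C)(C)C | starting material
7 | (4S,6S)-4,6-diethyl-3-methoxy-6-(prop-2-en-1-yl)-1,2-dioxane (C3 epimers) | C=CC[C@@]1(CC)C[C@H](CC)C(OC)OO1 | intermediate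
8 | tert-butyl[(1-methoxyethenyl)oxy]dimethylsilane | C=C(OC)O[Si](C)(C)C(C)(C)C | starting material
9 | methyl 2-[(3S,4S,6S)-4,6-diethyl-6-(prop-2-en-1-yl)-1,2-dioxan-3-yl]acetate | C=CC[C@@]1(CC)C[C@H](CC)[C@H](CC(=O)OC)OO1 | intermediate
10 | 2,5-dihydrofuran | C1=CCOC1 | starting material
11 | ethylmagnesium chloride | CC[Mg]Cl | starting material
12 | (2R)-2-ethylbut-3-en-1-ol | OC[C@H](CC)C=C | intermediate
13 | methyl 2-[(3S,4S,6S)-4,6-diethyl-6-[(2E,4R)-4-ethyl-5-hydroxypent-2-en-1-yl]-1,2-dioxan-3-yl]acetate | OC[C@H](CC)/C=C/C[C@@]1(CC)C[C@H](CC)[C@H](CC(=O)OC)OO1 | intermediate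
14 | methyl 2-[(3S,4S,6S)-4,6-diethyl-6-[(4R)-4-ethyl-5-hydroxypentyl]-1,2-dioxan-3-yl]acetate | OC[C@H](CC)CCC[C@@]1(CC)C[C@H](CC)[C@H](CC(=O)OC)OO1 | intermediate
15 | methyl 2-[(3S,4S,6S)-4,6-diethyl-6-[(4R)-4-ethyl-5-oxopentyl]-1,2-dioxan-3-yl]acetate | O=C[C@H](CC)CCC[C@@]1(CC)C[C@H](CC)[C@H](CC(=O)OC)OO1 | intermediate
16 | 1-phenyl-1H-tetrazole-5-thiol | Sc1nnnn1-c1ccccc1 | starting material
17 | 1-bromopropane | CCCBr | starting material
18 | 1-phenyl-5-(propylsulfanyl)-1H-tetrazole | CCCSc1nnnn1-c1ccccc1 | intermediate
19 | 1-phenyl-5-(propane-1-sulfonyl)-1H-tetrazole | CCCS(=O)(=O)c1nnnn1-c1ccccc1 | intermediate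
20 | methyl 2-[(3S,4S,6S)-4,6-diethyl-6-[(4R,5E)-4-ethyloct-5-en-1-yl]-1,2-dioxan-3-yl]acetate | CC/C=C/[C@H](CC)CCC[C@@]1(CC)C[C@H](CC)[C@H](CC(=O)OC)OO1 | target

Total step count: 11
Longest linear sequence: 8 steps (steps 1, 2, 3, 4, 6, 7, 8, 11)

Steps most likely to fail

1. Step 1 (Proposed new method). Alkyne oligomerisation or C–H dimerisation may outrun the cross-cycloaddition, and with no directing group on either partner the head-to-tail orientation and the alkene face may be poorly controlled. The fallback uses known chemistry and sets out from 2. Cycloaddition with dichloroketene (trichloroacetyl chloride, Zn–Cu, ether) should give racemic 2,2-dichloro-3-ethylcyclobutan-1-one F1. Zinc in acetic acid removes both chlorines to give the achiral 3-ethylcyclobutan-1-one F2. Enantiotopos-selective deprotonation with a chiral lithium amide (lithium bis(1-phenylethyl)amide, Me3SiCl present, THF, −100 °C) gives (S)-[(3-ethylcyclobut-1-en-1-yl)oxy]trimethylsilane F3. MeLi and then PhNTf2 convert it into (S)-3-ethylcyclobut-1-en-1-yl trifluoromethanesulfonate F4. Iron-catalysed cross-coupling with EtMgBr (Fe(acac)3, THF/NMP) brings the sequence back to the route at 3.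

2. Step 4. Ionisation of the secondary peroxyacetal may be slow enough for Lewis-acid-induced O–O heterolysis to compete, or the nucleophile may enter on the equatorial face and give the C3 epimer. The fallback sets out from 7. Mild aqueous acid hydrolyses the C3 methoxy group to (4S,6S)-4,6-diethyl-6-(prop-2-en-1-yl)-1,2-dioxan-3-ol F5, which equilibrates with its open γ-hydroperoxy aldehyde. Wittig olefination of that aldehyde with methyl (triphenylphosphoranylidene)acetate gives methyl (2E,4S,6S)-4,6-diethyl-6-hydroperoxynona-2,8-dienoate F6. Intramolecular 6-exo conjugate addition of the hydroperoxide (Et2NH, CF3CH2OH) closes the dioxane again and returns to the route at 9. The C3 epimers would be separated by chromatography and the unwanted one resubmitted to the equilibrating conditions.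

3. Step 11. The sulfonyl carbanion may deprotonate α to the ester and open the β-peroxy ester by elimination, or enolise the α-branched aldehyde and erode the side-chain stereocentre. The fallback sets out from 7 and installs the ester last, so that no base meets it.
- Cross-metathesis of 7 with 12 gives (2R,3E)-5-[(4S,6S)-4,6-diethyl-3-methoxy-1,2-dioxan-6-yl]-2-ethylpent-3-en-1-ol F7 (target ring numbering).
- Diimide reduction gives (2R)-5-[(4S,6S)-4,6-diethyl-3-methoxy-1,2-dioxan-6-yl]-2-ethylpentan-1-ol F8.
- Dess–Martin oxidation gives (2R)-5-[(4S,6S)-4,6-diethyl-3-methoxy-1,2-dioxan-6-yl]-2-ethylpentanal F9.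
- Julia–Kocienski olefination with 19 gives (4S,6S)-4,6-diethyl-6-[(4R,5E)-4-ethyloct-5-en-1-yl]-3-methoxy-1,2-dioxane F10.
- TiCl4-mediated addition of 8 at C3, as in step 4, comes back to the route at 20.

Further compounds
F1 | step 1 | 2,2-dichloro-3-ethylcyclobutan-1-one (racemic) | CCC1CC(=O)C1(Cl)Cl
F2 | step 1 | 3-ethylcyclobutan-1-one | CCC1CC(=O)C1
F3 | step 1 | (S)-[(3-ethylcyclobut-1-en-1-yl)oxy]trimethylsilane | C[Si](C)(C)OC1=C[C@@H](CC)C1
F4 | step 1 | (S)-3-ethylcyclobut-1-en-1-yl trifluoromethanesulfonate | O=S(=O)(OC1=C[C@@H](CC)C1)C(F)(F)F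
F5 | step 4 | (4S,6S)-4,6-diethyl-6-(prop-2-en-1-yl)-1,2-dioxan-3-ol | C=CC[C@@]1(CC)C[C@H](CC)C(O)OO1
F6 | step 4 | methyl (2E,4S,6S)-4,6-diethyl-6-hydroperoxynona-2,8-dienoate | C=CC[C@](CC)(OO)C[C@H](CC)/C=C/C(=O)OC
F7 | step 11 | (2R,3E)-5-[(4S,6S)-4,6-diethyl-3-methoxy-1,2-dioxan-6-yl]-2-ethylpent-3-en-1-ol | OC[C@H](CC)/C=C/C[C@@]1(CC)C[C@H](CC)C(OC)OO1
F8 | step 11 | (2R)-5-[(4S,6S)-4,6-diethyl-3-methoxy-1,2-dioxan-6-yl]-2-ethylpentan-1-ol | OC[C@H](CC)CCC[C@@]1(CC)C[C@H](CC)C(OC)OO1
F9 | step 11 | (2R)-5-[(4S,6S)-4,6-diethyl-3-methoxy-1,2-dioxan-6-yl]-2-ethylpentanal | O=C[C@H](CC)CCC[C@@]1(CC)C[C@H](CC)C(OC)OO1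
F10 | step 11 | (4S,6S)-4,6-diethyl-6-[(4R,5E)-4-ethyloct-5-en-1-yl]-3-methoxy-1,2-dioxane | CC/C=C/[C@H](CC)CCC[C@@]1(CC)C[C@H](CC)C(OC)OO1
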